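The benzene ring of the indole is taken apart at C3a–C7a, C4–C5 and C4–O, which leads back to a 3-bromofuran bonded through its C2 to N1, with a terminal alkyne on the nitrogen tether. The feature exploited is the 4-hydroxy-7-bromo pattern flanking the ring fusion: C7a, C7 (with its bromine), C6 and C5 are the four furan carbons, C3a and C4 are the alkyne carbons, and the C4 oxygen is the former furan ring oxygen. A single gold-catalysed furan-yne isomerisation therefore closes the benzene and pyrroline rings together. Its precursor is a methyl N-(3-bromofuran-2-yl) carbamate N-alkylated with a 3-substituted pent-4-ynoate, whose ester arm later grows into the pyrimidine.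

Key step: step 6

Assumption: (E)-pent-2-en-4-yn-1-ol 5 is treated as a purchasable alcohol (its Z isomer would give the same racemic ester 8).
Remark: compounds 8 to 16 carry the future C3 as a stereocentre and are used as racemates (14 as a mixture of diastereomers); step 8 erases this centre and the target is achiral.

Step 1
Reactants: 1 3-bromofuran-2-carboxylic acid
Product: 4 methyl (3-bromofuran-2-yl)carbamate, via 3-bromofuran-2-carbonyl azide 2 (not isolated), via 3-bromo-2-isocyanatofuran 3 (not isolated)
Conditions: DPPA, Et3N, PhMe, rt then 85 °C; MeOH, 70 °C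
Reagents that add atoms: diphenylphosphoryl azide [N-]=[N+]=NP(=O)(Oc1ccccc1)Oc1ccccc1; methanol CO
Why: Curtius rearrangement, in which the acyl azide loses N2 on heating with migration of furan C2 to nitrogen and methanol traps the isocyanate as a carbamate that keeps the 2-aminofuran stable.

Step 2
Reactants: 5 (E)-pent-2-en-4-yn-1-ol; 6 trimethyl orthoacetate
Product: 8 methyl 3-ethynylpent-4-enoate (racemic), via allyl ketene acetal 7 (not isolated)
Conditions: EtCO2H (cat.), xylene, 130 °C, MeOH distilled off
Reagents that add atoms: none
Why: Johnson–Claisen rearrangement, in which acid-catalysed exchange gives the allyl ketene acetal and its [3,3] shift forms the C–C bond at the alkyne-bearing alkene carbon, setting the new stereocentre without control (racemate, erased in step 8).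

Step 3
Reactants: 8 methyl 3-ethynylpent-4-enoate (racemic)
Product: 11 4-ethynyldihydrofuran-2(3H)-one (racemic), via methyl 3-formylpent-4-ynoate 9 (not isolated), via methyl 3-(hydroxymethyl)pent-4-ynoate 10 (not isolated)
Conditions: O3, CH2Cl2/MeOH, −78 °C (stopped at first blue colour); NaBH4, −78 → 0 °C; TsOH (cat.), CH2Cl2, rt
Reagents that add atoms: ozone O=[O+][O-]
Why: Ozonolysis with reductive work-up, in which ozone cleaves the monosubstituted alkene far faster than the terminal alkyne, NaBH4 reduces the peroxidic product to the primary alcohol and the γ-hydroxy ester lactonises under acid.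

Step 4
Reactants: 11 4-ethynyldihydrofuran-2(3H)-one (racemic)
Product: 12 methyl 3-(bromomethyl)pent-4-ynoate (racemic)
Conditions: dry HBr (sat.), MeOH, 0 °C → rt
Reagents that add atoms: hydrogen bromide Br; methanol CO
Why: Acid-mediated lactone opening, in which bromide attacks the O–CH2 carbon of the protonated lactone (SN2) and the liberated acid undergoes Fischer esterification, under conditions where ionic HBr addition to an isolated terminal alkyne is slow.

Step 5
Reactants: 4 methyl (3-bromofuran-2-yl)carbamate; 12 methyl 3-(bromomethyl)pent-4-ynoate (racemic)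
Product: 13 methyl 3-{[(3-bromofuran-2-yl)(methoxycarbonyl)amino]methyl}pent-4-ynoate (racemic)
Conditions: Cs2CO3, n-Bu4NI (cat.), DMF, 50 °C
Reagents that add atoms: none
Why: N-alkylation (SN2) of the carbamate anion, helped by in-situ Finkelstein exchange to the iodide at the β-branched primary carbon, while the mild carbonate base keeps ester enolisation and E2 elimination low.

Step 6
Reactants: 13 methyl 3-{[(3-bromofuran-2-yl)(methoxycarbonyl)amino]methyl}pent-4-ynoate (racemic)
Product: 15 methyl 7-bromo-4-hydroxy-3-(2-methoxy-2-oxoethyl)-2,3-dihydroindole-1-carboxylate (racemic), via C4–C5 arene oxide 14 (not isolated)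
Conditions: [(t-Bu)2(2-biphenylyl)P]Au(NCMe)SbF6 (monovalent gold, 3 mol %), CH2Cl2 (0.05 M), 4 Å MS, rt
Reagents that add atoms: none
Why: Proposed new method: the cationic gold centre activates the terminal alkyne, furan C2 (ipso to nitrogen) adds to the internal alkyne carbon through a cyclopropyl gold carbene, cleavage of the furan C2–O bond gives a gold carbene conjugated to a (Z)-enal, the aldehyde oxygen adds to the carbene carbon (C4–O) to give an oxepine that closes to the C4–C5 arene oxide, and this opens at C5–O with loss of the C4 proton to the phenol. The closest known reaction type is the gold-catalysed furan-yne phenol synthesis of furans that carry the alkyne on a carbon-linked tether at C2; a furan bearing nitrogen directly on C2 has not been used. The pyrroline ring closes 5-exo-dig (C3a–C7a) and the benzene ring closes by 6π electrocyclisation of the oxepine (C4–C5). No stereocentre is formed and the racemic C3 centre is a spectator. The step needs attack through furan C2 and not through the enamide carbon C3 or the carbamate oxygen, which the exo five-ring geometry, the bromine on C3 and a methyl carbamate that cannot lose its alkyl group (a tert-butyl carbamate would cyclise irreversibly onto a gold-activated alkyne) provide. It also needs the oxygen to stay on C4 against the pull of the nitrogen lone pair para to C5, which the acylated nitrogen beside the C7 bromine and the alkyl-substituted C3a (stabilising C5–O opening) are meant to secure; this is the main uncertainty.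

Step 7
Reactants: 15 methyl 7-bromo-4-hydroxy-3-(2-methoxy-2-oxoethyl)-2,3-dihydroindole-1-carboxylate (racemic)
Product: 16 methyl 7-bromo-4-methoxy-3-(2-methoxy-2-oxoethyl)-2,3-dihydroindole-1-carboxylate (racemic)
Conditions: MeI, K2CO3, acetone, 50 °C
Reagents that add atoms: iodomethane CI
Why: Williamson ether synthesis on the phenoxide, which gives an ether that survives base, DDQ and POBr3 and stops the phenol from lactonising onto the neighbouring ester arm.

Step 8
Reactants: 16 methyl 7-bromo-4-methoxy-3-(2-methoxy-2-oxoethyl)-2,3-dihydroindole-1-carboxylate (racemic)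
Product: 17 methyl 7-bromo-4-methoxy-3-(2-methoxy-2-oxoethyl)indole-1-carboxylate
Conditions: DDQ, PhMe, 100 °C
Reagents that add atoms: none
Why: DDQ dehydrogenation, in which hydride abstraction from benzylic C3 (assisted by the ortho methoxy group and N1) and loss of the C2 proton aromatise the pyrrole ring and erase the C3 stereocentre, the N-carbamate shielding the indole from over-oxidation.

Step 9
Reactants: 17 methyl 7-bromo-4-methoxy-3-(2-methoxy-2-oxoethyl)indole-1-carboxylate; 18 methyl formate
Product: 20 methyl 2-(7-bromo-4-methoxy-1H-indol-3-yl)-3-hydroxyprop-2-enoate (enol of the formyl ester), via methyl 2-(7-bromo-4-methoxy-1H-indol-3-yl)acetate 19 (not isolated)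
Conditions: NaOMe, MeOH/THF, 0 °C → rt; evaporate; NaH, HCO2Me, THF, 0 °C → rt; 1 M HCl to pH 4
Reagents that add atoms: none
Why: Methanolysis of the reactive N-acylindole carbamate followed by crossed Claisen condensation with non-enolisable methyl formate, driven by formation of the stabilised enolate of the β-formyl ester.

Step 10
Reactants: 20 methyl 2-(7-bromo-4-methoxy-1H-indol-3-yl)-3-hydroxyprop-2-enoate; 21 urea
Product: 23 5-(7-bromo-4-methoxy-1H-indol-3-yl)pyrimidine-2,4(1H,3H)-dione, via ureidoacrylate ester 22 (not isolated)
Conditions: urea, HCl (cat.), MeOH, 65 °C; then NaOMe, MeOH, 65 °C; HCl to pH 5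
Reagents that add atoms: none
Why: Classical uracil synthesis, in which acid-catalysed condensation of urea with the formyl (enol) carbon gives the ureidoacrylate and methoxide closes the ring by attack of the second urea nitrogen on the ester.

Step 11
Reactants: 23 5-(7-bromo-4-methoxy-1H-indol-3-yl)pyrimidine-2,4(1H,3H)-dione
Product: 24 7-bromo-3-(2,4-dibromopyrimidin-5-yl)-4-methoxy-1H-indole
Conditions: POBr3, PhNMe2, MeCN, 80 °C
Reagents that add atoms: phosphoryl bromide O=P(Br)(Br)Br
Why: Deoxybromination, in which both lactam oxygens are phosphorylated and displaced by bromide (addition–elimination), the aryl methyl ether and the indole N–H being inert under amine-buffered conditions.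

Step 12
Reactants: 24 7-bromo-3-(2,4-dibromopyrimidin-5-yl)-4-methoxy-1H-indole
Product: 25 2-bromo-5-(7-bromo-4-methoxy-1H-indol-3-yl)pyrimidin-4-amine
Conditions: NH3 (0.5 M in 1,4-dioxane), sealed tube, 40 °C
Reagents that add atoms: ammonia N
Why: Nucleophilic aromatic substitution, in which ammonia attacks C4' of the 2,4-dibromopyrimidine (the position para to N1', whose adduct is best stabilised) in preference to C2'.

Step 13
Reactants: 25 2-bromo-5-(7-bromo-4-methoxy-1H-indol-3-yl)pyrimidin-4-amine
Product: 26 3-(4-amino-2-bromopyrimidin-5-yl)-7-bromo-1H-indol-4-ol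
Conditions: BBr3, CH2Cl2, −78 °C → rt; H2O
Reagents that add atoms: none
Why: Lewis-acid ether cleavage, in which BBr3 coordinates the methoxy oxygen and bromide removes the methyl group (SN2), bromide being the only halide present so that no halogen exchange at C2' can occur.

Compound list
1 | 3-bromofuran-2-carboxylic acid | OC(=O)c1occc1Br | starting material
2 | 3-bromofuran-2-carbonyl azide | [N-]=[N+]=NC(=O)c1occc1Br | intermediate (not isolated)
3 | 3-bromo-2-isocyanatofuran | O=C=Nc1occc1Br | intermediate (not isolated)
4 | methyl (3-bromofuran-2-yl)carbamate | COC(=O)Nc1occc1Br | intermediate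
5 | (E)-pent-2-en-4-yn-1-ol | OC/C=C/C#C | starting material
6 | trimethyl orthoacetate | CC(OC)(OC)OC | starting material
7 | (E)-5-[(1-methoxyethenyl)oxy]pent-3-en-1-yne (allyl ketene acetal) | C=C(OC)OC/C=C/C#C | intermediate (not isolated)
8 | methyl 3-ethynylpent-4-enoate (racemic) | C=CC(C#C)CC(=O)OC | intermediate
9 | methyl 3-formylpent-4-ynoate (racemic) | C#CC(C=O)CC(=O)OC | intermediate (not isolated)
10 | methyl 3-(hydroxymethyl)pent-4-ynoate (racemic) | C#CC(CO)CC(=O)OC | intermediate (not isolated)
11 | 4-ethynyldihydrofuran-2(3H)-one (racemic) | O=C1CC(C#C)CO1 | intermediate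
12 | methyl 3-(bromomethyl)pent-4-ynoate (racemic) | C#CC(CBr)CC(=O)OC | intermediate
13 | methyl 3-{[(3-bromofuran-2-yl)(methoxycarbonyl)amino]methyl}pent-4-ynoate (racemic) | C#CC(CC(=O)OC)CN(C(=O)OC)c1occc1Br | intermediate
14 | methyl 7-bromo-4,5-epoxy-3-(2-methoxy-2-oxoethyl)-2,3,4,5-tetrahydroindole-1-carboxylate (C4–C5 arene oxide, mixture of diastereomers) | COC(=O)CC1CN(C(=O)OC)C2=C1C1OC1C=C2Br | intermediate (not isolated)
15 | methyl 7-bromo-4-hydroxy-3-(2-methoxy-2-oxoethyl)-2,3-dihydroindole-1-carboxylate (racemic) | COC(=O)CC1CN(C(=O)OC)c2c(Br)ccc(O)c21 | intermediate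
16 | methyl 7-bromo-4-methoxy-3-(2-methoxy-2-oxoethyl)-2,3-dihydroindole-1-carboxylate (racemic) | COC(=O)CC1CN(C(=O)OC)c2c(Br)ccc(OC)c21 | intermediate
17 | methyl 7-bromo-4-methoxy-3-(2-methoxy-2-oxoethyl)indole-1-carboxylate | COC(=O)Cc1cn(C(=O)OC)c2c(Br)ccc(OC)c12 | intermediate
18 | methyl formate | COC=O | starting material
19 | methyl 2-(7-bromo-4-methoxy-1H-indol-3-yl)acetate | COC(=O)Cc1c[nH]c2c(Br)ccc(OC)c12 | intermediate (not isolated)
20 | methyl 2-(7-bromo-4-methoxy-1H-indol-3-yl)-3-hydroxyprop-2-enoate (enol of the formyl ester, E/Z mixture) | COC(=O)C(=CO)c1c[nH]c2c(Br)ccc(OC)c12 | intermediate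
21 | urea | NC(N)=O | starting material
22 | methyl 2-(7-bromo-4-methoxy-1H-indol-3-yl)-3-(carbamoylamino)prop-2-enoate (ureidoacrylate ester) | COC(=O)C(=CNC(N)=O)c1c[nH]c2c(Br)ccc(OC)c12 | intermediate (not isolated)
23 | 5-(7-bromo-4-methoxy-1H-indol-3-yl)pyrimidine-2,4(1H,3H)-dione | COc1ccc(Br)c2[nH]cc(-c3c[nH]c(=O)[nH]c3=O)c12 | intermediate
24 | 7-bromo-3-(2,4-dibromopyrimidin-5-yl)-4-methoxy-1H-indole | COc1ccc(Br)c2[nH]cc(-c3cnc(Br)nc3Br)c12 | intermediate
25 | 2-bromo-5-(7-bromo-4-methoxy-1H-indol-3-yl)pyrimidin-4-amine | COc1ccc(Br)c2[nH]cc(-c3cnc(Br)nc3N)c12 | intermediate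
26 | 3-(4-amino-2-bromopyrimidin-5-yl)-7-bromo-1H-indol-4-ol | Nc1nc(Br)ncc1-c1c[nH]c2c(Br)ccc(O)c12 | target

Total step count: 13.
Longest linear sequence: 12 steps (from 5 through steps 2 to 13).

Steps most likely to fail

Step 6 (the proposed new method; its fallback uses known chemistry). What may go wrong: the nitrogen lone pair is conjugated through C7a=C3a to the gold carbene, so the ring-opened intermediate may close C4 directly onto the aldehyde carbon, or the arene oxide may open at C4–O; either leaves the oxygen on C5, para to nitrogen. Capture of the alkyne by the enamide carbon and acid-induced decomposition of the amidofuran are further failure processes. Fallback: the furan series is abandoned, so this path sets out from no numbered intermediate but from purchased 1-bromo-4-methoxy-2-nitrobenzene F1, which takes the place of compounds 1 to 17. A Bartoli indole synthesis on this ortho-bromonitroarene (CH2=CHMgBr, 3 equiv, THF, −40 °C) should give 7-bromo-4-methoxy-1H-indole F2. C3–H alkylation of F2 with methyl diazoacetate under Cu(OTf)2 (divalent copper, cat., CH2Cl2, rt) should then give methyl 2-(7-bromo-4-methoxy-1H-indol-3-yl)acetate, which is compound 19. The route resumes there with the formylation stage of step 9.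

Step 5. What may go wrong: substitution at the β-branched primary carbon is slow, so E2 elimination across the propargylic C–H, enolate closure to a cyclopropane or decomposition of the carbamate anion can outrun N-alkylation. Fallback: the C–N bond is made by conjugate addition instead of substitution and the alkyne is installed last; the path sets out from compound 4 and comes back at compound 13. Purchased methyl 4-oxobutanoate F3 is α-methylenated (aq. CH2O, pyrrolidine/EtCO2H cat., i-PrOH, 45 °C) to methyl 3-formylbut-3-enoate F4. Base-catalysed aza-Michael addition of 4 to F4 (DBU cat., MeCN, 0 °C) should give methyl 3-{[(3-bromofuran-2-yl)(methoxycarbonyl)amino]methyl}-4-oxobutanoate F5. Seyferth–Gilbert homologation of F5 with the Bestmann–Ohira reagent (dimethyl (1-diazo-2-oxopropyl)phosphonate, K2CO3, MeOH, 0 °C) then converts the formyl group into the terminal alkyne of 13.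

Step 12. What may go wrong: loss of site selectivity, with ammonia attacking the unhindered C2' beside or instead of the C4' position next to the bulky indolyl group, or substitution at both positions. Fallback: the two positions are differentiated before any bromine is introduced; the path sets out from compound 23 and comes back at compound 25. C4'-selective thionation (Lawesson's reagent, 1,4-dioxane, 100 °C) should give 5-(7-bromo-4-methoxy-1H-indol-3-yl)-4-thioxo-3,4-dihydropyrimidin-2(1H)-one F6. Ammonolysis of the thioamide (NH3, MeOH, sealed tube, 100 °C) should give 4-amino-5-(7-bromo-4-methoxy-1H-indol-3-yl)pyrimidin-2(1H)-one F7. POBr3 (PhNMe2, MeCN, 80 °C) then brominates the single remaining lactam position to give 25.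

Further compounds
F1 | step 6 | 1-bromo-4-methoxy-2-nitrobenzene | COc1ccc(Br)c([N+](=O)[O-])c1
F2 | step 6 | 7-bromo-4-methoxy-1H-indole | COc1ccc(Br)c2[nH]ccc12
F3 | step 5 | methyl 4-oxobutanoate | COC(=O)CCC=O
F4 | step 5 | methyl 3-formylbut-3-enoate | COC(=O)CC(=C)C=O
F5 | step 5 | methyl 3-{[(3-bromofuran-2-yl)(methoxycarbonyl)amino]methyl}-4-oxobutanoate (racemic) | COC(=O)CC(C=O)CN(C(=O)OC)c1occc1Br
F6 | step 12 | 5-(7-bromo-4-methoxy-1H-indol-3-yl)-4-thioxo-3,4-dihydropyrimidin-2(1H)-one | COc1ccc(Br)c2[nH]cc(-c3c[nH]c(=O)[nH]c3=S)c12
F7 | step 12 | 4-amino-5-(7-bromo-4-methoxy-1H-indol-3-yl)pyrimidin-2(1H)-one | COc1ccc(Br)c2[nH]cc(-c3c[nH]c(=O)nc3N)c12
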